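**Retrosynthetic overview**

- Ring numbering used in the discussion (p-menthane style): C1 = alkene carbon bearing CH3, C2 = alkene CH, C3 = CH bearing the biaryl, C4 = CH bearing isopropyl, C5 and C6 = CH2. The biaryl diol (both arene rings, both allyl groups) is bought as magnolol and is never built.
- Last disconnection: the C3–aryl bond, made by Friedel–Crafts allylation of magnolol with the C1–C2–C3 allyl cation of (4S)-piperitol; attack anti to the C4 isopropyl group gives the trans C3/C4 pair.
- (4S)-Piperitol comes from racemic piperitone by asymmetric hydrogenation with dynamic kinetic resolution, because C4 epimerises next to the C3 carbonyl.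
- The cyclohexene, the only ring that is formed, is closed in one flask from tert-butyl 2-isopropylacetoacetate and methyl vinyl ketone: Michael addition makes C4–C5, the ester is lost as isobutene and CO2, and aldol condensation makes C1=C2.
- Enabling feature: C3 is allylic to C1=C2 and benzylic to a phenol ring, so its aryl bond can be made last from a cation and C3 can be a ketone carbon at the key step. C2 and C4 are then its two enolisable α-carbons and C3/C1 form a 1,5-dicarbonyl pair, the retron of a Michael–aldol annulation.

Key step: step 2

Remark: compound names use cyclohexenyl numbering (C1 = carbon bearing oxygen or aryl, C6 = carbon bearing isopropyl), the discussion uses the p-menthane numbering above. The catalyst antipode in step 3 is assigned by analogy with 2-isopropylcyclohexanone and would be exchanged for its mirror image if the sense of induction on the enone proved opposite.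

Step 1
Reactants: 1 tert-butyl acetoacetate; 2 2-iodopropane
Product: 3 tert-butyl 2-isopropyl-3-oxobutanoate (racemic)
Conditions: t-BuOK (1.05 equiv), 2-iodopropane (1.5 equiv), t-BuOH, 80 °C
Reagents that add atoms: none
Why: Acetoacetic ester alkylation (SN2 of the potassium enolate on the secondary iodide), in which the protic solvent favours C- over O-alkylation and matches the ester; the new stereocentre (future C4) is formed racemic and becomes an enolate again in step 2.

Step 2
Reactants: 3 tert-butyl 2-isopropyl-3-oxobutanoate; 4 methyl vinyl ketone
Product: 7 (±)-piperitone (rac-6-isopropyl-3-methylcyclohex-2-en-1-one), via Michael adduct 5 (not isolated), via 3-isopropylheptane-2,6-dione 6 (not isolated)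
Conditions: 4 (1.3 equiv), Cs2CO3 (0.1 equiv), MeCN, 25 °C; then TsOH·H2O (0.3 equiv), PhMe, 80 to 110 °C, Dean–Stark
Reagents that add atoms: none
Why: Cs2CO3 generates the enolate of 3 at its only acidic carbon (the future C4), which adds in Michael fashion to C5 of 4 to give 5 and so forms C4–C5; TsOH then cleaves the tert-butyl ester (isobutene) and the resulting β-keto acid loses CO2 to give 1,5-diketone 6. Acid-catalysed enolisation of the C3 ketone towards its methyl group (C2), aldol addition to the C1 carbonyl and dehydration form C1=C2; the closest known reaction type is the Robinson annulation in its acetoacetic ester variant (Michael addition, decarboxylation, aldol condensation). The single ring closes in the 6-(enolendo)-exo-trig mode. The only stereocentre, C4, is created without control and is deliberately left racemic, because it is epimerisable next to the C3 carbonyl and is fixed in step 3. The step needs regioselectivity twice: the ester restricts the Michael donor to C4, and the α-isopropyl branch, which shields the C3 carbonyl, together with decarboxylation before cyclisation, directs the aldol closure from C2 to C1 rather than attack of the butenone-derived methyl group on C3. A second Michael addition is excluded because 5 has no acidic hydrogen left at C4.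

Step 3
Reactants: 7 (±)-piperitone
Product: 8 (1R,6S)-6-isopropyl-3-methylcyclohex-2-en-1-ol (cis-piperitol, 4S in p-menthane numbering)
Conditions: RuCl2[(R)-BINAP][(S,S)-DPEN] (0.5 mol %), t-BuOK (0.2 equiv), H2 (8 atm), i-PrOH, 25 °C
Reagents that add atoms: none
Why: Carbonyl-selective Noyori asymmetric hydrogenation with dynamic kinetic resolution, a reaction type known for 2-isopropylcyclohexanone and for cyclic enones: t-BuOK interconverts the enantiomers of 7 through the C4 enolate, the chiral ruthenium hydride reduces the (S)-ketone preferentially and delivers hydride to the carbonyl face anti to the isopropyl group, so C4 should be fixed as S and the carbinol carbon as R, the latter being of no consequence because it becomes planar in step 4.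

Step 4
Reactants: 8 (1R,6S)-6-isopropyl-3-methylcyclohex-2-en-1-ol; 9 magnolol
Product: 10 5,5'-diallyl-3-[(1S,6S)-6-isopropyl-3-methylcyclohex-2-en-1-yl]-[1,1'-biphenyl]-2,2'-diol (CNP0249009.1)
Conditions: 9 (3 equiv), BF3·OEt2 (0.3 equiv) on basic Al2O3, CH2Cl2, 0 to 25 °C
Reagents that add atoms: none
Why: Friedel–Crafts allylation of a phenol by an allylic alcohol (the reaction type that joins p-menthenyl cations to resorcinols): BF3 ionises 8 to the C1–C2–C3 allyl cation, which is attacked by the free position ortho to a hydroxyl group of 9 (the two rings are equivalent) at its less substituted terminus C3 and on the face anti to the adjacent isopropyl group, which should set C3 as S, trans to C4, while the excess of 9 suppresses alkylation of the second ring.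

**Compound list**

1 | tert-butyl acetoacetate (tert-butyl 3-oxobutanoate) | CC(=O)CC(=O)OC(C)(C)C | starting material
2 | 2-iodopropane | CC(C)I | starting material
3 | tert-butyl 2-isopropyl-3-oxobutanoate (racemic) | CC(=O)C(C(C)C)C(=O)OC(C)(C)C | intermediate
4 | methyl vinyl ketone (but-3-en-2-one) | CC(=O)C=C | starting material
5 | tert-butyl 2-acetyl-2-isopropyl-5-oxohexanoate (racemic; Michael adduct, not isolated) | CC(=O)CCC(C(C)C)(C(C)=O)C(=O)OC(C)(C)C | intermediate
6 | 3-isopropylheptane-2,6-dione (racemic; not isolated) | CC(=O)CCC(C(C)C)C(C)=O | intermediate
7 | (±)-piperitone, rac-6-isopropyl-3-methylcyclohex-2-en-1-one | CC1=CC(=O)C(C(C)C)CC1 | intermediate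
8 | (1R,6S)-6-isopropyl-3-methylcyclohex-2-en-1-ol (cis-piperitol) | O[C@H]1C=C(C)CC[C@H]1C(C)C | intermediate
9 | magnolol, 5,5'-diallyl-[1,1'-biphenyl]-2,2'-diol | C=CCc1ccc(O)c(-c2cc(CC=C)ccc2O)c1 | starting material
10 | 5,5'-diallyl-3-[(1S,6S)-6-isopropyl-3-methylcyclohex-2-en-1-yl]-[1,1'-biphenyl]-2,2'-diol (CNP0249009.1) | C=CCc1ccc(O)c(-c2cc(CC=C)cc([C@@H]3C=C(C)CC[C@H]3C(C)C)c2O)c1 | target

Total step count: 4. Longest linear sequence: 4 steps (1 to 3 to 7 to 8 to 10; magnolol enters in the last step).

**Steps most likely to fail**

The hydrogenation (step 3) is the least secure. Epimerisation of C4 may be slower than reduction, so that the dynamic resolution degrades to a plain kinetic resolution; the base may also divert the enone, or the ring alkene may be reduced in competition. The fallback sets out from 7 and comes back at 8. Luche reduction (NaBH4, CeCl3·7H2O, MeOH, −78 °C) should give racemic cis-piperitol F1 after removal of the minor trans isomer. Lipase-catalysed transesterification (Burkholderia cepacia lipase, vinyl acetate, t-BuOMe, 30 °C) is then expected, by the empirical rule for lipases and secondary alcohols, to acylate the (1S)-enantiomer to (1S,6R)-6-isopropyl-3-methylcyclohex-2-en-1-yl acetate F2 and to leave 8, which is separated by chromatography.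

The Friedel–Crafts coupling (step 4) comes next. The allyl cation may lose a proton and be re-protonated, which would erode the configuration at C4; the new ortho-phenol may add to the ring alkene under the acid; and the second ring may be alkylated as well. The fallback avoids a free cation; it sets out from 9 and 8 and comes back at 10. Magnolol 9 is converted into 5,5'-diallyl-2,2'-bis(methoxymethoxy)-1,1'-biphenyl F3 (MOMCl, i-Pr2NEt, CH2Cl2). F3 is lithiated ortho to one OMOM group (s-BuLi, TMEDA, THF, −78 °C) and transmetalated in the same flask with ZnCl2 to arylzinc chloride F4. Alcohol 8 is converted into methyl (1R,6S)-6-isopropyl-3-methylcyclohex-2-en-1-yl carbonate F5 (ClCO2Me, pyridine). A Negishi-type allyl–aryl coupling of F4 with F5 (Pd(PPh3)4, THF, 25 °C) follows: zerovalent palladium ionises the carbonate with inversion and the aryl group is delivered from the metal with retention at the less substituted allyl terminus C3. This should give the trans bis(methoxymethyl) ether of the target F6 with net inversion, and HCl in MeOH at 25 °C removes the MOM groups to give 10.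

The key annulation (step 2) is third. Conjugate addition of the hindered α-isopropyl enolate may be sluggish, and the aldol closure may run in the unwanted sense (butenone-derived methyl onto the hindered carbonyl) if cyclisation outruns decarboxylation. The fallback sets out from 4 and comes back at 7. 4-Methyl-1-(triphenylphosphoranylidene)pentan-2-one F7, made from methyl 3-methylbutanoate and Ph3P=CH2 (2 equiv), is deprotonated at its only acidic carbon (the future C4) with LiN(i-Pr)2 (THF, −78 °C) and added to 4. After protonation, the keto ylide 3-isopropyl-1-(triphenylphosphoranylidene)heptane-2,6-dione F8 closes on heating (toluene, 80 °C) by intramolecular Wittig reaction, which can only form C1=C2, to give 7.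

**Further compounds**

F1 | step 3 | racemic cis-piperitol, rac-(1R,6S)-6-isopropyl-3-methylcyclohex-2-en-1-ol (both enantiomers shown) | O[C@H]1C=C(C)CC[C@H]1C(C)C.O[C@@H]1C=C(C)CC[C@@H]1C(C)C
F2 | step 3 | (1S,6R)-6-isopropyl-3-methylcyclohex-2-en-1-yl acetate | CC(=O)O[C@@H]1C=C(C)CC[C@@H]1C(C)C
F3 | step 4 | 5,5'-diallyl-2,2'-bis(methoxymethoxy)-1,1'-biphenyl | C=CCc1ccc(OCOC)c(-c2cc(CC=C)ccc2OCOC)c1
F4 | step 4 | [5,5'-diallyl-2,2'-bis(methoxymethoxy)-[1,1'-biphenyl]-3-yl]zinc chloride | Cl[Zn]c1cc(CC=C)cc(-c2cc(CC=C)ccc2OCOC)c1OCOC
F5 | step 4 | methyl (1R,6S)-6-isopropyl-3-methylcyclohex-2-en-1-yl carbonate | COC(=O)O[C@H]1C=C(C)CC[C@H]1C(C)C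
F6 | step 4 | 5,5'-diallyl-3-[(1S,6S)-6-isopropyl-3-methylcyclohex-2-en-1-yl]-2,2'-bis(methoxymethoxy)-1,1'-biphenyl | C=CCc1ccc(OCOC)c(-c2cc(CC=C)cc([C@@H]3C=C(C)CC[C@H]3C(C)C)c2OCOC)c1
F7 | step 2 | 4-methyl-1-(triphenylphosphoranylidene)pentan-2-one | CC(C)CC(=O)C=P(c1ccccc1)(c1ccccc1)c1ccccc1
F8 | step 2 | 3-isopropyl-1-(triphenylphosphoranylidene)heptane-2,6-dione (racemic) | CC(=O)CCC(C(C)C)C(=O)C=P(c1ccccc1)(c1ccccc1)c1ccccc1
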